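**Assumption:** the target has no stereogenic centre and no stereogenic double bond, so "single enantiomer" is met by the constitution alone. It is drawn as the free bis(hydrogen sulfate), which is released from its dipotassium salt only in the last operation, and ketone 1 is taken as a catalogue compound.

## The problem

- The skeleton is a flavone: benzo ring A (C5–C8a), pyranone ring C (O1, C2, C3, C4) and phenyl ring B on C2. It has no stereocentre, and ring construction is standard.
- The difficulty is the oxygen pattern. Five oxygens sit on the periphery (O3, O5, O7, O3', O4'), and only O3 and O3' carry SO3H.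
- The oxygens that must stay free are the reactive ones. O7–H and O4'–H are each conjugated to the C4 carbonyl and are the most acidic, so sulfation of the pentahydroxy compound goes first to the wrong places.
- The hardest pair is O3'/O4'. They are the neighbouring oxygens of a catechol on ring B and differ little in acidity and in steric environment, so any plan that makes the catechol first must then tell them apart.
- O3 is an enol oxygen. The free 3-hydroxyflavone is degraded by base and oxidants; its sulfate is not.
- Aryl and enol sulfate monoesters do not survive hot acid, Lewis acids or silica chromatography as free acids. They must come late, and the unmasking of O5 and O7 after them must be neutral.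
- The feature that the key step uses: O3' sits on C3', which is ortho to O4'. C1', para to O4', is quaternary (bond to C2), and C3' and C5' are interchanged by rotation about C1'–C2. A ring-B 4'-phenoxide therefore has only one kind of nucleophilic C–H carbon.
- O3 and O3' are exactly the two oxygens that a 5,7,4'-trioxygenated flavone lacks. Both can therefore be added as C–O bonds after the skeleton exists, and O3' can arrive already bonded to sulfur.

## Retrosynthesis

**12 ⇐ 11 ⇐ 10.** The two benzyl C–O bonds at O5 and O7 are cut last. Benzyl is chosen because ring A must carry no ionisable oxygen in the key step, and because hydrogenolysis is the one deprotection that needs neither acid nor nucleophile, both of which threaten the sulfates. The forward step must leave two sulfate esters and the C2=C3 bond alone. The acid form 12 is generated from salt 11 only at the end.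

**10 ⇐ 9 (⇐ 8).** The C3'–O3' bond is cut with the sulfate still on the oxygen. The neighbouring cut, O3'–S, leads back to a catechol and to the O3'/O4' problem. A cut at C1'–C2 only moves that problem into a building block. The chosen cut removes the problem: precursor 9 has a plain 4-hydroxyphenyl ring B, and its phenoxide is asked to attack peroxydisulfate through C3'. The oxygen that is created is the one that bears sulfur, so an O4'-sulfate cannot form. The forward reaction must tolerate the 3-sulfate and the benzyl ethers. The alkali it needs also releases the phenoxide from pivalate 8 in the same flask.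

**8 ⇐ 7.** The O3–S bond is cut. In 7, O3–H is the only hydroxyl (O5, O7 benzylated, O4' acylated), so sulfation needs no selectivity. Sulfating here, before ring B is oxidised, also means the labile enol is already masked when strong base and an oxidant are used in the key step.

**7 ⇐ 5 (via 6).** The C3–O3 bond is cut. The oxygen is delivered to the enol-ether-like C2=C3 bond of flavone 5 by a dioxirane, and the epoxide 6 isomerises to the flavonol. The alternative, closing a chalcone directly to the flavonol with alkaline peroxide, is diverted towards aurones by a 6'-alkoxy group, which this series has. The 4'-pivalate is needed here so that the oxidant does not attack a free phenol.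

**5 ⇐ 4 ⇐ 3 ⇐ 1 + 2.** The acyl–O4' bond is cut first. Then the O1–C2 bond is cut (oxidative cyclisation of a 2'-hydroxychalcone), and then the Cα=Cβ bond of chalcone 3 (aldol condensation). This leads to ketone 1, which carries ring A with O5 and O7 already benzylated, and to 4-hydroxybenzaldehyde 2. Ring B enters as the simplest possible phenol.

## Roads not taken

**Alternative 1:** the most obvious plan cuts both O–S bonds at once.
- Cut and forward step: quercetin A1 is partially benzylated to 7,4'-di-O-benzylquercetin A2. O3–H and O3'–H are sulfated together with an SO3–amine complex to give A4, and the benzyl groups are removed by hydrogenolysis.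
- Weakness: everything depends on kinetic discrimination among the hydroxyls of A1 in the alkylation, in particular O4' against O3' of the catechol. Any 7,3'-di-O-benzyl isomer A3 is carried on to the 3,4'-disulfate, a constitutional isomer of the target with the same charge and polarity.
- Further weakness: the chelated O5–H is free during sulfation.
- Comparison: this plan is not longer than the chosen one. Its regiochemistry, however, is settled by separating isomers, whereas in the chosen plan the wrong isomer has no pathway by which to form.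

**Alternative 2:** cut the O4'–S bond of a 3',4'-cyclic sulfate.
- Cut and forward step: 5,7-di-O-benzylquercetin A5 would be closed at the catechol with a sulfuryl reagent and sulfated at O3 to give A6. Hydroxide would then open the cyclic sulfate at sulfur and expel the O4' phenoxide, which is the better leaving group because it is conjugated to C4=O.
- Weakness: the two S–O(aryl) bonds differ only in leaving-group ability, so both monosulfates must be expected.
- Further weakness: A5 needs a catechol carried through the flavonol synthesis under a third, orthogonal protecting group, and O3–H competes for the sulfuryl reagent. The run-up is longer and the selectivity is less secure than when O3' is created already sulfated.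

**Alternative 3:** cut C3–O3 and C3'–O3' together.
- Cut and forward step: flavone 4 would be treated with two equivalents of peroxydisulfate, aiming at 10 in one step. C3 is a conceivable site: it is the β-carbon of the enol ether O1–C2=C3 and the vinylogous position of the 4'-phenoxide through C1' and C2.
- Weakness: persulfate attack at such a vinylogous carbon has no close precedent, and ortho attack is the established course. The reaction should therefore stop at the 3'-sulfate A7.
- Further weakness: A7 lacks O3 and cannot be advanced, because introducing O3 would then need an electrophilic oxidant in the presence of a free phenol. Two successive low-converting persulfate substitutions on one molecule would also multiply the loss.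
- Comparison: the chosen plan keeps the idea for the position where the reactivity is known and sets O3 by precedented means.

Key step: step 6

## Route

**Step 1**
Reactants: 1 1-[2,4-bis(benzyloxy)-6-hydroxyphenyl]ethan-1-one; 2 4-hydroxybenzaldehyde
Product: 3 (E)-1-[2,4-bis(benzyloxy)-6-hydroxyphenyl]-3-(4-hydroxyphenyl)prop-2-en-1-one
Conditions: KOH (50% aq.), EtOH, rt, 48 h; then 1 M HCl to pH 4
Reagents that add atoms: none
Why: Claisen–Schmidt condensation: the enolate of 1 adds to 2 and E1cB dehydration gives the thermodynamically favoured E-enone, whose geometry is consumed in step 2. Direct use of the free 4-hydroxyaldehyde in concentrated alkali is an established way to 4-hydroxy-2'-hydroxy-4',6'-dialkoxychalcones, and the chelated 2'-OH needs no protection.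

**Step 2**
Reactants: 3 (E)-1-[2,4-bis(benzyloxy)-6-hydroxyphenyl]-3-(4-hydroxyphenyl)prop-2-en-1-one
Product: 4 5,7-bis(benzyloxy)-2-(4-hydroxyphenyl)-4H-chromen-4-one
Conditions: I2 (10 mol%), DMSO, 130 °C; aq. Na2S2O3 work-up
Reagents that add atoms: none
Why: Iodine-catalysed oxidative cyclisation of a 2'-hydroxychalcone: 6-endo oxa-Michael closure forms O1–C2, α-iodination and loss of HI form C2=C3, and DMSO reoxidises iodide. Benzyl ethers and a free ring-B phenol are routinely carried through this reaction.

**Step 3**
Reactants: 4 5,7-bis(benzyloxy)-2-(4-hydroxyphenyl)-4H-chromen-4-one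
Product: 5 4-[5,7-bis(benzyloxy)-4-oxo-4H-chromen-2-yl]phenyl pivalate
Conditions: PivCl, Et3N, DMAP (cat.), CH2Cl2, 0 °C to rt
Reagents that add atoms: pivaloyl chloride, CC(C)(C)C(Cl)=O
Why: O-acylation of the only free hydroxyl. The pivalate makes ring B inert to the electrophilic oxidant of step 4, leaves O3–H as the only hydroxyl in step 5, and is the one group that the alkali of step 6 removes.

**Step 4**
Reactants: 5 4-[5,7-bis(benzyloxy)-4-oxo-4H-chromen-2-yl]phenyl pivalate
Product: 7 4-[5,7-bis(benzyloxy)-3-hydroxy-4-oxo-4H-chromen-2-yl]phenyl pivalate, via 2,3-epoxide 6 (not isolated)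
Conditions: DMDO (acetone), CH2Cl2, 0 °C to rt; then p-TsOH·H2O (cat.), CH2Cl2, rt
Reagents that add atoms: dimethyldioxirane, CC1(C)OO1
Why: Dioxirane epoxidation of the enol-ether-like C2=C3 bond of a 5-alkoxyflavone, then acid-catalysed opening at C2 (cation stabilised by O1 and the aryl group) and loss of H3; this is the standard flavone-to-flavonol conversion. The two stereocentres of racemic 6 disappear on aromatisation.

**Step 5**
Reactants: 7 4-[5,7-bis(benzyloxy)-3-hydroxy-4-oxo-4H-chromen-2-yl]phenyl pivalate
Product: 8 potassium 5,7-bis(benzyloxy)-4-oxo-2-[4-(pivaloyloxy)phenyl]-4H-chromen-3-yl sulfate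
Conditions: SO3·pyridine, pyridine, 50 °C; then aq. KHCO3, 0 °C; C18 (H2O/MeOH)
Reagents that add atoms: sulfur trioxide–pyridine complex, [O-]S(=O)(=O)[n+]1ccccc1; potassium hydrogen carbonate, [K+].OC([O-])=O
Why: Sulfation of the enolic O3–H with an SO3–amine complex, as practised on O3 of protected flavonols. Compound 7 has no other hydroxyl, and the near-neutral bicarbonate work-up keeps both sulfate and pivalate.

**Step 6**
Reactants: 8 potassium 5,7-bis(benzyloxy)-4-oxo-2-[4-(pivaloyloxy)phenyl]-4H-chromen-3-yl sulfate
Product: 10 dipotassium 5,7-bis(benzyloxy)-2-[4-hydroxy-3-(sulfonatooxy)phenyl]-4-oxo-4H-chromen-3-yl sulfate, via dipotassium phenoxide 9 (not isolated)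
Conditions: 2 M aq. KOH–pyridine, rt (pivalate cleavage); then K2S2O8 (aq., slow addition), 10 °C to rt, 24–48 h; AcOH to pH 7; C18 (H2O/MeOH)
Reagents that add atoms: potassium peroxydisulfate, [K+].[K+].[O-]S(=O)(=O)OOS(=O)(=O)[O-]; potassium hydroxide, [K+].[OH-]
Why: Elbs persulfate oxidation, run so that the primary aryl sulfate is kept instead of being hydrolysed. Hydroxide first cleaves the pivalate, so 9 carries a single phenoxide, O4'; O5 and O7 are benzyl ethers and cannot take part. The phenoxide attacks through carbon on a peroxide oxygen of peroxydisulfate (SN2 displacement at oxygen, sulfate as leaving group), and the resulting 6-(sulfonatooxy)cyclohexa-2,4-dienone re-aromatises by loss of H3' to the 4'-hydroxy-3'-sulfate. The closest known reactions are the ortho Elbs oxidation of para-substituted, acceptor-bearing phenols to catechol monosulfates (4-nitrophenol to 2-hydroxy-5-nitrophenyl sulfate) and the nuclear persulfate oxidations of hydroxyflavones. No ring is closed and no stereocentre is formed. The step needs site selectivity and O-regiochemistry: C1' is quaternary, C3 already bears its sulfate, and C3' and C5' are interchanged by rotation about C1'–C2, so only one constitution can result and the sulfate is necessarily on the new oxygen, never on O4'. A second attack at C5' is disfavoured because the product is a weaker and more highly charged nucleophile, and unreacted 9 can be carried through a second cycle. The 3-sulfate keeps the enol inert to alkaline oxidation, and sulfate monoester anions do not hydrolyse in cold alkali.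

**Step 7**
Reactants: 10 dipotassium 5,7-bis(benzyloxy)-2-[4-hydroxy-3-(sulfonatooxy)phenyl]-4-oxo-4H-chromen-3-yl sulfate
Product: 12 quercetin 3,3'-bis(hydrogen sulfate), via dipotassium salt 11 (not isolated)
Conditions: H2 (1 atm), 10% Pd/C, MeOH–H2O, rt; filter; then 1 M HCl (2 equiv), 0 °C, C18 desalting, freeze-drying
Reagents that add atoms: none
Why: Hydrogenolysis of aryl benzyl ethers needs neither acid nor nucleophile and should leave aryl sulfate salts and the pyranone C2=C3 bond untouched. The acid form is released with exactly two equivalents of cold HCl and desalted at once, because aryl hydrogen sulfates hydrolyse under acid catalysis when warmed or concentrated.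

## Compound list

1 | 1-[2,4-bis(benzyloxy)-6-hydroxyphenyl]ethan-1-one | CC(=O)c1c(O)cc(OCc2ccccc2)cc1OCc1ccccc1 | starting material
2 | 4-hydroxybenzaldehyde | O=Cc1ccc(O)cc1 | starting material
3 | (E)-1-[2,4-bis(benzyloxy)-6-hydroxyphenyl]-3-(4-hydroxyphenyl)prop-2-en-1-one | O=C(/C=C/c1ccc(O)cc1)c1c(O)cc(OCc2ccccc2)cc1OCc1ccccc1 | intermediate
4 | 5,7-bis(benzyloxy)-2-(4-hydroxyphenyl)-4H-chromen-4-one (5,7-di-O-benzylapigenin) | O=c1cc(-c2ccc(O)cc2)oc2cc(OCc3ccccc3)cc(OCc3ccccc3)c12 | intermediate
5 | 4-[5,7-bis(benzyloxy)-4-oxo-4H-chromen-2-yl]phenyl pivalate | CC(C)(C)C(=O)Oc1ccc(-c2cc(=O)c3c(OCc4ccccc4)cc(OCc4ccccc4)cc3o2)cc1 | intermediate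
6 | 2,3-epoxide of 5 (2,3-epoxyflavanone; racemic, oxirane necessarily cis-fused across C2–C3) | CC(C)(C)C(=O)Oc1ccc(cc1)C12OC1C(=O)c1c(OCc3ccccc3)cc(OCc3ccccc3)cc1O2 | intermediate (not isolated)
7 | 4-[5,7-bis(benzyloxy)-3-hydroxy-4-oxo-4H-chromen-2-yl]phenyl pivalate | CC(C)(C)C(=O)Oc1ccc(-c2oc3cc(OCc4ccccc4)cc(OCc4ccccc4)c3c(=O)c2O)cc1 | intermediate
8 | potassium 5,7-bis(benzyloxy)-4-oxo-2-[4-(pivaloyloxy)phenyl]-4H-chromen-3-yl sulfate | [K+].CC(C)(C)C(=O)Oc1ccc(-c2oc3cc(OCc4ccccc4)cc(OCc4ccccc4)c3c(=O)c2OS(=O)(=O)[O-])cc1 | intermediate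
9 | dipotassium 5,7-bis(benzyloxy)-2-(4-oxidophenyl)-4-oxo-4H-chromen-3-yl sulfate | [K+].[K+].[O-]c1ccc(-c2oc3cc(OCc4ccccc4)cc(OCc4ccccc4)c3c(=O)c2OS(=O)(=O)[O-])cc1 | intermediate (not isolated)
10 | dipotassium 5,7-bis(benzyloxy)-2-[4-hydroxy-3-(sulfonatooxy)phenyl]-4-oxo-4H-chromen-3-yl sulfate (5,7-di-O-benzylquercetin 3,3'-disulfate, dipotassium salt) | [K+].[K+].O=c1c(OS(=O)(=O)[O-])c(-c2ccc(O)c(OS(=O)(=O)[O-])c2)oc2cc(OCc3ccccc3)cc(OCc3ccccc3)c12 | intermediate
11 | dipotassium 5,7-dihydroxy-2-[4-hydroxy-3-(sulfonatooxy)phenyl]-4-oxo-4H-chromen-3-yl sulfate (quercetin 3,3'-disulfate, dipotassium salt) | [K+].[K+].O=c1c(OS(=O)(=O)[O-])c(-c2ccc(O)c(OS(=O)(=O)[O-])c2)oc2cc(O)cc(O)c12 | intermediate (not isolated)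
12 | quercetin 3,3'-bis(hydrogen sulfate) | O=c1c(OS(=O)(=O)O)c(-c2ccc(O)c(OS(=O)(=O)O)c2)oc2cc(O)cc(O)c12 | target

## Step count and least certain steps

Total step count: 7. Longest linear sequence: 7 steps (from 1; aldehyde 2 enters in step 1).

**Step 6 (key step).**
- Risk: slow C–O bond formation. The phenoxide of 9 is delocalised into the C4 carbonyl and is a weak carbon nucleophile, so peroxydisulfate may be lost to homolysis and to radical coupling of the phenoxide before substitution is complete.
- Fallback (from 1, returning at 11): O3' is brought in with the aldehyde and told apart from O4' by a benzyl group already in place. Claisen–Schmidt condensation of 1 with commercial 4-(benzyloxy)-3-hydroxybenzaldehyde (KOH, EtOH) should give (E)-1-[2,4-bis(benzyloxy)-6-hydroxyphenyl]-3-[4-(benzyloxy)-3-hydroxyphenyl]prop-2-en-1-one F1. I2 (cat.)/DMSO then gives 5,7-bis(benzyloxy)-2-[4-(benzyloxy)-3-hydroxyphenyl]-4H-chromen-4-one F2. Pivaloylation gives 2-(benzyloxy)-5-[5,7-bis(benzyloxy)-4-oxo-4H-chromen-2-yl]phenyl pivalate F3. DMDO followed by TsOH gives 2-(benzyloxy)-5-[5,7-bis(benzyloxy)-3-hydroxy-4-oxo-4H-chromen-2-yl]phenyl pivalate F4. K2CO3/MeOH removes the pivalate to give 5,7,4'-tri-O-benzylquercetin F5. Excess SO3·pyridine, then KHCO3, sulfates O3 and O3' together to give dipotassium 5,7,4'-tri-O-benzylquercetin 3,3'-disulfate F6. Hydrogenolysis (H2, Pd/C) of the three benzyl ethers gives 11, which is acidified to 12 as in step 7.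

**Step 1.**
- Risk: sluggish aldol addition. In alkali the aldehyde 2 is present as its phenoxide, which lowers the electrophilicity of the formyl group and leaves time for retro-aldol and disproportionation pathways.
- Fallback (from 1, returning at 4): the aldol partner is made neutral and the phenol is revealed only after ring closure. Condensation of 1 with 4-(methoxymethoxy)benzaldehyde (KOH, EtOH) should give (E)-1-[2,4-bis(benzyloxy)-6-hydroxyphenyl]-3-[4-(methoxymethoxy)phenyl]prop-2-en-1-one F7. I2 (cat.)/DMSO gives 5,7-bis(benzyloxy)-2-[4-(methoxymethoxy)phenyl]-4H-chromen-4-one F8. Dilute HCl in MeOH at rt then cleaves the acetal to give 4.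

**Step 2.**
- Risk: loss of the O5 benzyl group. The hydrogen iodide formed at 130 °C can cleave the ether peri to the carbonyl with chelation assistance, and nuclear iodination of the electron-rich ring A can compete.
- Fallback (from 3, returning at 4): ring closure and dehydrogenation are separated. NaOAc in refluxing EtOH should close 3 by oxa-Michael addition to racemic 5,7-bis(benzyloxy)-2-(4-hydroxyphenyl)chroman-4-one F9, and DDQ in refluxing dioxane then dehydrogenates C2–C3 to give 4.

**Step 4.**
- Risk: incomplete oxygen transfer to the C2=C3 bond, which is deactivated by the C4 carbonyl, with slow oxidation of the benzylic C–H bonds by the excess dioxirane needed.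
- Fallback (from 5, returning at 7): the oxygen is introduced through a C3 anion instead of through the alkene. LDA in THF at −78 °C should lithiate C3 of 5, and B(OMe)3 then gives dimethyl {5,7-bis(benzyloxy)-4-oxo-2-[4-(pivaloyloxy)phenyl]-4H-chromen-3-yl}boronate F10. Oxidation with H2O2/AcOH gives 7.

## Further compounds

F1 | step 6 | (E)-1-[2,4-bis(benzyloxy)-6-hydroxyphenyl]-3-[4-(benzyloxy)-3-hydroxyphenyl]prop-2-en-1-one | O=C(/C=C/c1ccc(OCc2ccccc2)c(O)c1)c1c(O)cc(OCc2ccccc2)cc1OCc1ccccc1
F2 | step 6 | 5,7-bis(benzyloxy)-2-[4-(benzyloxy)-3-hydroxyphenyl]-4H-chromen-4-one | O=c1cc(-c2ccc(OCc3ccccc3)c(O)c2)oc2cc(OCc3ccccc3)cc(OCc3ccccc3)c12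
F3 | step 6 | 2-(benzyloxy)-5-[5,7-bis(benzyloxy)-4-oxo-4H-chromen-2-yl]phenyl pivalate | CC(C)(C)C(=O)Oc1cc(-c2cc(=O)c3c(OCc4ccccc4)cc(OCc4ccccc4)cc3o2)ccc1OCc1ccccc1
F4 | step 6 | 2-(benzyloxy)-5-[5,7-bis(benzyloxy)-3-hydroxy-4-oxo-4H-chromen-2-yl]phenyl pivalate | CC(C)(C)C(=O)Oc1cc(-c2oc3cc(OCc4ccccc4)cc(OCc4ccccc4)c3c(=O)c2O)ccc1OCc1ccccc1
F5 | step 6 | 5,7,4'-tri-O-benzylquercetin | O=c1c(O)c(-c2ccc(OCc3ccccc3)c(O)c2)oc2cc(OCc3ccccc3)cc(OCc3ccccc3)c12
F6 | step 6 | dipotassium 5,7,4'-tri-O-benzylquercetin 3,3'-disulfate | [K+].[K+].O=c1c(OS(=O)(=O)[O-])c(-c2ccc(OCc3ccccc3)c(OS(=O)(=O)[O-])c2)oc2cc(OCc3ccccc3)cc(OCc3ccccc3)c12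
F7 | step 1 | (E)-1-[2,4-bis(benzyloxy)-6-hydroxyphenyl]-3-[4-(methoxymethoxy)phenyl]prop-2-en-1-one | COCOc1ccc(/C=C/C(=O)c2c(O)cc(OCc3ccccc3)cc2OCc2ccccc2)cc1
F8 | step 1 | 5,7-bis(benzyloxy)-2-[4-(methoxymethoxy)phenyl]-4H-chromen-4-one | COCOc1ccc(-c2cc(=O)c3c(OCc4ccccc4)cc(OCc4ccccc4)cc3o2)cc1
F9 | step 2 | 5,7-bis(benzyloxy)-2-(4-hydroxyphenyl)chroman-4-one (racemic) | O=C1CC(c2ccc(O)cc2)Oc2cc(OCc3ccccc3)cc(OCc3ccccc3)c12
F10 | step 4 | dimethyl {5,7-bis(benzyloxy)-4-oxo-2-[4-(pivaloyloxy)phenyl]-4H-chromen-3-yl}boronate | COB(OC)c1c(-c2ccc(OC(=O)C(C)(C)C)cc2)oc2cc(OCc3ccccc3)cc(OCc3ccccc3)c2c1=O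
A1 | alternative 1 | quercetin | O=c1c(O)c(-c2ccc(O)c(O)c2)oc2cc(O)cc(O)c12
A2 | alternative 1 | 7,4'-di-O-benzylquercetin | O=c1c(O)c(-c2ccc(OCc3ccccc3)c(O)c2)oc2cc(OCc3ccccc3)cc(O)c12
A3 | alternative 1 | 7,3'-di-O-benzylquercetin | O=c1c(O)c(-c2ccc(O)c(OCc3ccccc3)c2)oc2cc(OCc3ccccc3)cc(O)c12
A4 | alternative 1 | dipotassium 7,4'-di-O-benzylquercetin 3,3'-disulfate | [K+].[K+].O=c1c(OS(=O)(=O)[O-])c(-c2ccc(OCc3ccccc3)c(OS(=O)(=O)[O-])c2)oc2cc(OCc3ccccc3)cc(O)c12
A5 | alternative 2 | 5,7-di-O-benzylquercetin | O=c1c(O)c(-c2ccc(O)c(O)c2)oc2cc(OCc3ccccc3)cc(OCc3ccccc3)c12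
A6 | alternative 2 | potassium 5,7-bis(benzyloxy)-2-(2,2-dioxo-1,3,2-benzodioxathiol-5-yl)-4-oxo-4H-chromen-3-yl sulfate | [K+].O=c1c(OS(=O)(=O)[O-])c(-c2ccc3OS(=O)(=O)Oc3c2)oc2cc(OCc3ccccc3)cc(OCc3ccccc3)c12
A7 | alternative 3 | potassium 5-[5,7-bis(benzyloxy)-4-oxo-4H-chromen-2-yl]-2-hydroxyphenyl sulfate | [K+].O=c1cc(-c2ccc(O)c(OS(=O)(=O)[O-])c2)oc2cc(OCc3ccccc3)cc(OCc3ccccc3)c12
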